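**Retrosynthetic overview**
- Both pyranone rings are removed first. Each goes back, through cyclodehydration and a Baker–Venkataraman acyl shift, to an o-(3-phenylpropanoyloxy)acetophenone. The target thus reduces to a tetrahydroxy-diacetylbiphenyl and 3-phenylpropanoyl chloride.
- The acetyl group on the resorcinol-derived ring (ring A) is disconnected as a Friedel–Crafts acetylation, which leaves a 6-aryl-2,3-dihydroxyacetophenone (ring B).
- Feature used: in the 8-hydroxychromone unit, O1 (on C8a) and the C8 hydroxyl are the two oxygens of a catechol, and the biaryl carbon C5 lies para to C8 and is bonded to C4a, which carries the C4 carbonyl. In the o-quinone of the ring B acetophenone this carbon is therefore the β-position of a ring enone and of the acetyl enone at once, while its partner, C6 of the 7-hydroxychromone unit, is C4 of a resorcinol diether, the most nucleophilic carbon of that ring.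
- The C5–C6 biaryl bond is therefore cut as a metal-free C–H/C–H union of anodically generated 3-acetyl-1,2-benzoquinone with 1,3-dimethoxybenzene.
- Ring order: both benzene rings are bought and joined in step 1, and both pyranone rings are closed together in step 8.

Key step: step 1

Assumption: the target has no stereocentre and its biaryl axis is drawn without a configurational descriptor, so no atroposelection is attempted.

**Step 1**
Reactants: 1 2',3'-dihydroxyacetophenone; 2 1,3-dimethoxybenzene
Product: 5 1-[6-(2,4-dimethoxyphenyl)-2,3-dihydroxyphenyl]ethanone, via 3-acetyl-1,2-benzoquinone 3 (not isolated), via 4-aryl-3-acetyl-1,2-benzoquinone 4 (not isolated)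
Conditions: graphite anode, Pt-wire cathode, undivided cell, constant current (about 5 mA cm-2, 2.2–2.5 F mol-1), 2 (5 equiv), Bu4NPF6 (0.1 M), CF3CO2H (1 equiv), HFIP, rt; then EtOAc, aq. Na2S2O4 wash
Reagents that add atoms: none
Why: Proposed new method: at a potential far below that needed to oxidise 2, the graphite anode strips two electrons and two protons from catechol 1 to give acyl-o-quinone 3, which hydrogen bonding to HFIP and the added acid make more electrophilic; C4 of 2 then adds in a Friedel–Crafts-type conjugate addition to the quinone CH adjacent to the acetyl-bearing carbon, and loss of the arenium proton followed by enolisation delivers catechol 5 with the new aryl–aryl bond at C6 of the acetophenone ring. The closest known reaction types are the anodic oxidation of catechols with in-situ Michael capture of the o-quinone by carbon nucleophiles and the acid-promoted arylation of 2-acyl-1,4-benzoquinones by electron-rich arenes at the carbon next to the acyl group; pairing a 3-acyl-1,2-benzoquinone with a simple arene is the extrapolation. One sigma bond between two sp2 carbons is formed, no ring is closed and no stereocentre arises. The selectivity needed on the quinone is attack at C4 rather than C5: C4 is the β-carbon of both the C2 ring enone and the exocyclic acetyl enone, C5 is β only to the C1 carbonyl, and this double activation, the same bias that steers nucleophiles to C3 of 2-acyl-1,4-benzoquinones, has to outweigh the extra crowding beside the acetyl group; on the arene, C4 is preferred to C2, which is flanked by both methoxyls. Because 5 is easier to oxidise than 1, part of it should be carried on to quinone 4, but there the doubly activated carbon is already occupied and the methyl ethers leave no free phenol that could close a dibenzofuran, so the Na2S2O4 wash should return 4 to 5.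

**Step 2**
Reactants: 5 1-[6-(2,4-dimethoxyphenyl)-2,3-dihydroxyphenyl]ethanone
Product: 6 3-acetyl-4-(2,4-dimethoxyphenyl)benzene-1,2-diyl diacetate
Conditions: Ac2O (3 equiv), pyridine, DMAP (cat.), CH2Cl2, 0 °C to rt
Reagents that add atoms: acetic anhydride, CC(=O)OC(C)=O
Why: DMAP-catalysed O-acetylation caps both catechol hydroxyls, which removes the oxidation-prone, Lewis-acid-binding diol and deactivates ring B so that the next electrophile can only enter ring A.

**Step 3**
Reactants: 6 3-acetyl-4-(2,4-dimethoxyphenyl)benzene-1,2-diyl diacetate; 7 acetyl chloride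
Product: 8 3-acetyl-4-(5-acetyl-2,4-dimethoxyphenyl)benzene-1,2-diyl diacetate
Conditions: 7 (1.5 equiv), SnCl4 (3 equiv), CH2Cl2, 0 °C to rt; dilute aq. HCl work-up
Reagents that add atoms: acetyl chloride 7, CC(=O)Cl
Why: Friedel–Crafts acylation goes to C5 of ring A, para to the C2 methoxyl and ortho to the C4 methoxyl, because C3 is wedged between two methoxyls and ring B carries three acceptor groups, while the mild Lewis acid SnCl4 at or below room temperature should not trigger Fries migration of the aryl acetates.

**Step 4**
Reactants: 8 3-acetyl-4-(5-acetyl-2,4-dimethoxyphenyl)benzene-1,2-diyl diacetate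
Product: 9 1-[5-(2-acetyl-3,4-dihydroxyphenyl)-2,4-dimethoxyphenyl]ethanone
Conditions: HCl (cat., 1.25 M in MeOH), MeOH, 50 °C, argon
Reagents that add atoms: none
Why: Acid-catalysed transesterification passes both acetyl groups of the activated aryl esters to methanol, and working on the acid side keeps the liberated catechol from air oxidation and spares the ketones and methyl ethers.

**Step 5**
Reactants: 9 1-[5-(2-acetyl-3,4-dihydroxyphenyl)-2,4-dimethoxyphenyl]ethanone
Product: 10 1-[5-(2-acetyl-3,4-dihydroxyphenyl)-2,4-dihydroxyphenyl]ethanone
Conditions: BBr3 (6 equiv), CH2Cl2, -78 °C to rt; then ice-water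
Reagents that add atoms: none
Why: In this BBr3 aryl methyl ether cleavage boron binds each methoxyl oxygen and bromide takes the methyl group by SN2 attack, the ether ortho to the acetyl going first through chelation and the excess reagent (sized for the catechol and both ketones, which also bind boron) taking the second, after which hydrolysis of the aryl borates frees the phenols.

**Step 6**
Reactants: 10 1-[5-(2-acetyl-3,4-dihydroxyphenyl)-2,4-dihydroxyphenyl]ethanone; 11 3-phenylpropanoyl chloride
Product: 12 tetrakis(3-phenylpropanoate) of 10 (all four phenols esterified)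
Conditions: 11 (6 equiv), pyridine, DMAP (0.2 equiv), 0 °C to 40 °C
Reagents that add atoms: 3-phenylpropanoyl chloride 11, O=C(Cl)CCc1ccccc1
Why: Einhorn-type acylation with DMAP nucleophilic catalysis and excess acid chloride overcomes the hydrogen bonding of the two chelated phenols, and it also drains back to the open ketone any cyclic hemiketal formed between the ring A hydroxyl ortho to the biaryl bond and the ring B acetyl group.

**Step 7**
Reactants: 12 tetrakis(3-phenylpropanoate) of 10
Product: 13 bis(1,3-diketone) diester (each acetyl is now a 3-oxo-5-phenylpentanoyl group with a free ortho phenol; the ring B ester at the former C3' oxygen and the ring A ester ortho to the biaryl bond are retained)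
Conditions: KOtBu (3.0 equiv), THF, 0 °C to rt; then cold 1 M HCl
Reagents that add atoms: none
Why: In this twofold Baker–Venkataraman rearrangement each acetyl enolate attacks the carbonyl of its ortho ester through a six-membered cyclic transition state and collapses to a phenoxide and a stabilised diketonate, whereas the two esters with no ortho acetyl group lack this pathway and are due for removal anyway should the base take some of them.

**Step 8**
Reactants: 13 bis(1,3-diketone) diester
Product: 14 bischromone bis(3-phenylpropanoate) (the target esterified at its C7 and C8 hydroxyls)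
Conditions: p-TsOH·H2O (0.2 equiv), toluene, reflux, Dean–Stark trap
Reagents that add atoms: none
Why: In this acid-catalysed cyclodehydration each free phenol adds to the distal ketone of its 1,3-diketone (6-exo-trig hemiketal formation) and loss of water gives the conjugated 4-pyranone, while azeotropic removal of water keeps the two aryl esters intact.

**Step 9**
Reactants: 14 bischromone bis(3-phenylpropanoate)
Product: 15 7-hydroxy-6-[8-hydroxy-4-oxo-2-(2-phenylethyl)-4H-chromen-5-yl]-2-(2-phenylethyl)-4H-chromen-4-one (target CNP0279305.0)
Conditions: K2CO3 (3 equiv), MeOH/THF, 0 °C to rt; then 1 M HCl to pH 4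
Reagents that add atoms: none
Why: Carbonate-mediated methanolysis cleaves the two activated aryl esters at room temperature, conditions under which the chromone rings should stay closed, and acidification returns the two phenols.

**Compound list**
1 | 2',3'-dihydroxyacetophenone | CC(=O)c1cccc(O)c1O | starting material
2 | 1,3-dimethoxybenzene | COc1cccc(OC)c1 | starting material
3 | 3-acetyl-1,2-benzoquinone | CC(=O)C1=CC=CC(=O)C1=O | intermediate
4 | 3-acetyl-4-(2,4-dimethoxyphenyl)-1,2-benzoquinone | CC(=O)C1=C(c2ccc(OC)cc2OC)C=CC(=O)C1=O | intermediate
5 | 1-[6-(2,4-dimethoxyphenyl)-2,3-dihydroxyphenyl]ethanone | CC(=O)c1c(O)c(O)ccc1-c1ccc(OC)cc1OC | intermediate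
6 | 3-acetyl-4-(2,4-dimethoxyphenyl)benzene-1,2-diyl diacetate | CC(=O)c1c(OC(C)=O)c(OC(C)=O)ccc1-c1ccc(OC)cc1OC | intermediate
7 | acetyl chloride | CC(=O)Cl | starting material
8 | 3-acetyl-4-(5-acetyl-2,4-dimethoxyphenyl)benzene-1,2-diyl diacetate | CC(=O)c1c(OC(C)=O)c(OC(C)=O)ccc1-c1cc(C(C)=O)c(OC)cc1OC | intermediate
9 | 1-[5-(2-acetyl-3,4-dihydroxyphenyl)-2,4-dimethoxyphenyl]ethanone | CC(=O)c1c(O)c(O)ccc1-c1cc(C(C)=O)c(OC)cc1OC | intermediate
10 | 1-[5-(2-acetyl-3,4-dihydroxyphenyl)-2,4-dihydroxyphenyl]ethanone | CC(=O)c1c(O)c(O)ccc1-c1cc(C(C)=O)c(O)cc1O | intermediate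
11 | 3-phenylpropanoyl chloride | O=C(Cl)CCc1ccccc1 | starting material
12 | tetrakis(3-phenylpropanoate) of 10 | CC(=O)c1c(OC(=O)CCc2ccccc2)c(OC(=O)CCc2ccccc2)ccc1-c1cc(C(C)=O)c(OC(=O)CCc2ccccc2)cc1OC(=O)CCc1ccccc1 | intermediate
13 | bis(1,3-diketone) diester | O=C(CCc1ccccc1)CC(=O)c1c(O)c(OC(=O)CCc2ccccc2)ccc1-c1cc(C(=O)CC(=O)CCc2ccccc2)c(O)cc1OC(=O)CCc1ccccc1 | intermediate
14 | bischromone bis(3-phenylpropanoate) | O=c1cc(CCc2ccccc2)oc2cc(OC(=O)CCc3ccccc3)c(-c3ccc(OC(=O)CCc4ccccc4)c4oc(CCc5ccccc5)cc(=O)c34)cc12 | intermediate
15 | 7-hydroxy-6-[8-hydroxy-4-oxo-2-(2-phenylethyl)-4H-chromen-5-yl]-2-(2-phenylethyl)-4H-chromen-4-one | O=c1cc(CCc2ccccc2)oc2cc(O)c(-c3ccc(O)c4oc(CCc5ccccc5)cc(=O)c34)cc12 | target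

Total step count: 9. Longest linear sequence: 9 steps (1 to 15).

**Steps most likely to fail**

**Step 1 (bears the new-method label).**
- What may go wrong: the arene may attack the less crowded quinone CH that is β to only one carbonyl. The arylation may be slow enough for the quinone to dimerise or decompose. A second arylation may follow re-oxidation of the product.
- The fallback sets out from 1 and returns at 10, using known chemistry only.
- Compound 1 is O-methylated twice (MeI, K2CO3, DMF) to 2',3'-dimethoxyacetophenone F1.
- NBS in DMF should then brominate para to the C3' methoxyl, the pattern known for 2,3-dimethoxybenzaldehyde, whose flanked C2 methoxyl is twisted out of conjugation. This gives 6'-bromo-2',3'-dimethoxyacetophenone F2.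
- Suzuki–Miyaura coupling with commercial 2,4-dimethoxyphenylboronic acid (Pd(PPh3)4, K2CO3, dioxane/water, 90 °C) gives 1-[6-(2,4-dimethoxyphenyl)-2,3-dimethoxyphenyl]ethanone F3.
- Friedel–Crafts acetylation with 7 and SnCl4, directed to ring A as in step 3, gives 1-[5-(2-acetyl-3,4-dimethoxyphenyl)-2,4-dimethoxyphenyl]ethanone F4.
- Excess BBr3 in CH2Cl2 cleaves all four methyl ethers to give 10.

**Step 7.**
- What may go wrong: the ortho esters may be lost to alkoxide attack or ketene-type elimination before they migrate. O-to-O acyl migration within the catechol ring may be followed by a second C-acylation. The enolisable esters may self-condense.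
- The fallback sets out from 9 and returns at 15. It replaces the intramolecular acyl shift in a tetraester by an intermolecular crossed Claisen condensation with inert ether spectators.
- Compound 9 is methylated on both catechol oxygens (MeI, K2CO3, DMF) to the tetramethyl ether F4 already described.
- BCl3 (about 2.4 equiv, CH2Cl2, -78 to 0 °C) removes, by chelation control, only the two methyl ethers ortho to the acetyl groups. This gives 1-[5-(2-acetyl-3-hydroxy-4-methoxyphenyl)-2-hydroxy-4-methoxyphenyl]ethanone F5.
- Excess NaH and ethyl 3-phenylpropanoate in refluxing THF acylate both methyl ketone enolates to give the bis(1,3-diketone) dimethyl ether F6.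
- Catalytic HCl in hot AcOH closes both rings to give the 7,8'-di-O-methyl ether of the target F7.
- BBr3 in CH2Cl2 frees the two phenols to give 15.

**Step 3.**
- What may go wrong: the many carbonyl and ether donors may sequester the Lewis acid so that the acylation stalls. If the reaction is forced, Fries migration or loss of the acetate protecting groups may follow.
- The fallback sets out from 6 and returns at 8. It installs the acetyl group by cross-coupling instead of electrophilic acylation.
- NBS in MeCN brominates ring A at the same C5 position to give 3-acetyl-4-(5-bromo-2,4-dimethoxyphenyl)benzene-1,2-diyl diacetate F8.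
- Stille coupling with tributyl(1-ethoxyvinyl)stannane (PdCl2(PPh3)2, toluene, 100 °C) gives the 1-ethoxyvinyl arene F9.
- Brief treatment with 1 M HCl in THF at rt hydrolyses the enol ether to the methyl ketone 8 without touching the acetates.

**Further compounds**
F1 | step 1 | 2',3'-dimethoxyacetophenone | CC(=O)c1cccc(OC)c1OC
F2 | step 1 | 6'-bromo-2',3'-dimethoxyacetophenone | CC(=O)c1c(Br)ccc(OC)c1OC
F3 | step 1 | 1-[6-(2,4-dimethoxyphenyl)-2,3-dimethoxyphenyl]ethanone | CC(=O)c1c(OC)c(OC)ccc1-c1ccc(OC)cc1OC
F4 | step 1 | 1-[5-(2-acetyl-3,4-dimethoxyphenyl)-2,4-dimethoxyphenyl]ethanone | CC(=O)c1c(OC)c(OC)ccc1-c1cc(C(C)=O)c(OC)cc1OC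
F5 | step 7 | 1-[5-(2-acetyl-3-hydroxy-4-methoxyphenyl)-2-hydroxy-4-methoxyphenyl]ethanone | CC(=O)c1c(O)c(OC)ccc1-c1cc(C(C)=O)c(O)cc1OC
F6 | step 7 | bis(1,3-diketone) dimethyl ether | O=C(CCc1ccccc1)CC(=O)c1c(O)c(OC)ccc1-c1cc(C(=O)CC(=O)CCc2ccccc2)c(O)cc1OC
F7 | step 7 | 7-methoxy-6-[8-methoxy-4-oxo-2-(2-phenylethyl)-4H-chromen-5-yl]-2-(2-phenylethyl)-4H-chromen-4-one | O=c1cc(CCc2ccccc2)oc2cc(OC)c(-c3ccc(OC)c4oc(CCc5ccccc5)cc(=O)c34)cc12
F8 | step 3 | 3-acetyl-4-(5-bromo-2,4-dimethoxyphenyl)benzene-1,2-diyl diacetate | CC(=O)c1c(OC(C)=O)c(OC(C)=O)ccc1-c1cc(Br)c(OC)cc1OC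
F9 | step 3 | 3-acetyl-4-[5-(1-ethoxyvinyl)-2,4-dimethoxyphenyl]benzene-1,2-diyl diacetate | C=C(OCC)c1cc(-c2ccc(OC(C)=O)c(OC(C)=O)c2C(C)=O)c(OC)cc1OC
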